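All runs stem from a simulated flask for an exercise, and the scatter is random.

In millimoles per litre the two runs show what percentages hide. In Monday's run, 8 mM of starting material holds target near 36.2% of the charge, which is 2.90 mM. In Tuesday's run, 18 mM holds near 20.4%, which is 3.67 mM. In both runs the target is flat from the first reading, and the starting material reads close to nothing, given a scatter of 1.5 percentage points.

| flask | starting material | gas | remark | time |
|---|---|---|---|---|
| Monday's | 8 mM | 6.9 mM (held) | run made earlier |  |
| Tuesday's | 18 mM | 6.9 mM (held) | run made earlier |  |
| flask | 12 mM | 6.9 mM (held) |  | 4.0 d |

| run | time / d | starting material / % | target / % |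
|---|---|---|---|
| Monday's | 0.417 | 0 | 34 |
| Monday's | 0.833 | 1 | 36 |
| Monday's | 1.25 | 0 | 37 |
| Monday's | 2.50 | 0 | 39 |
| Monday's | 5.00 | 0 | 35 |
| Tuesday's | 0.417 | 1 | 20 |
| Tuesday's | 0.833 | 0 | 21 |
| Tuesday's | 1.25 | 1 | 21 |
| Tuesday's | 2.50 | 2 | 19 |
| Tuesday's | 5.00 | 2 | 21 |

(readings scatter by 1.5 percentage points)

- at the start none of the gas is in solution
- the reaction counts as stopped when no species that holds the starting material changes by six tenths of a point or more over the second half of the time

1. the state of affairs at 4.0 d: stopped, and by what, or still going (all of the starting material has reacted / forward and back rates have come level / it is still moving)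
2. how much of the starting material has reacted by 4.0 d
3. how much target there is at 4.0 d, in percent of the starting material charged

My own reckoning freezes the dissolved gas at a constant level. The route to target is then pseudo-first-order in starting material, and I take the competing route to be second order. Their rates are level at one amount of starting material. Let f be that amount as a fraction of the charge; summing over the whole consumption, the yield is f times the logarithm of one plus the inverse of f. Monday's mean yield needs an amount of 1.60 mM, which is an f of 20.0%, and Tuesday's needs 1.38 mM, which is an f of 7.67%. Their mean, 1.49 mM, read off scattered yields, is the crossover amount, the amount of starting material at which both routes consume it equally fast. The two values part, and the suspect is the frozen gas, since none is in solution at the start. The flask's 12 mM lies between the two charges, so f is 12.4% and the yield 27.4%.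

The forecast goes another way over the same readings: “Interpolating on log concentration gives about” 27%, with 99.5% reacted and the state at 4.0 d given as: all of the starting material has reacted. The agreement tests the shape of the curve, not the readings.

    gas ⇌ reagent, rate k1*(csat - [reagent]) (kL = 5.00 × 10⁻⁴ s⁻¹)
    starting material + reagent → target + released group (k = 0.0600 M⁻¹ s⁻¹)
    2 starting material → self-condensation product (k = 0.0470 M⁻¹ s⁻¹)

The flask gives 27.6% target and 100% conversion: all of the starting material has reacted. Reagent, the gas in solution, entered while starting material was consumed: half of the uptake came by 0.612 h and half of the target by 0.752 h. From 0.400 d the flask held 27.6% target, 72.4% self-condensation product and 6.90 mM reagent, with 0% starting material. The simulated yield, with the time held, has moved by 5 points at a charge of 9.40 mM or 15.8 mM. For the neighbour with 30 mM, the crossover amount gives 15.2%, and that flask holds 13.5%.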